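The ring of the 2,5-dihydro-1-benzoxepine is cut at C2–C3. C2 is an isolated methylene between the ring oxygen O1 and the alkene carbon C3, so it is treated as an aryloxymethyl cation. C3=C4 is a cis alkene inside the seven-membered ring, so it is carried by a Z-vinylsilane whose silicon sits on C3. In one operation the key step ionises a phenol methylthiomethyl ether, joins C2 to C3 by ipso substitution of silicon, closes the oxepine and fixes the ring alkene. Its precursor is the dihydrochalcone with a (Z)-3-(trimethylsilyl)but-2-enyl chain at C5a, the methylthiomethyl ether on O1 and four phenol acetates.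

Key step: step 9

Remarks on the chemistry
- The target has no stereocentre and is achiral, so there is no enantiomer to select. The only stereochemical element of the route is the Z geometry of the vinylsilane, set in step 1 and carried with retention through steps 3 and 9.
- Ring atoms carry benzoxepine locants (O1, C2, C3, C4, C5, C5a, C6–C9, C9a). In the open-chain intermediates the ketone-bearing ring carries primed locants (C1' acyl, C3' side chain, O4' becomes O1).
- Precursor design: the cation source is an O,S-acetal because a thiophile ionises it at sulfur only, whereas an O,O-acetal under Lewis acid would expel the phenoxide. S-Methylation is used because halonium or sulfenyl halide activators would attack the vinylsilane. All other phenols are acetates, which deactivate both arenes and come off together at the end.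
- The dihydrochalcone core is made in one step from phloroglucinol and 3-(3,4-dihydroxyphenyl)propanoic acid, so no protecting groups are needed before the acetates.

Step 1
Reactants: 1 but-2-yn-1-ol
Product: 3 (2Z)-3-iodobut-2-en-1-ol, via cyclic sodium alkenylalanate 2 (not isolated)
Conditions: Red-Al, Et2O, 0 °C to rt; then I2, THF, −78 to 0 °C; aq. Rochelle salt/Na2S2O3 work-up
Reagents that add atoms: iodine, II
Why: Hydroxyl-directed anti-hydroalumination of the propargylic alcohol places aluminium on C3 cis to the carbinol carbon, and iodinolysis of the C–Al bond with retention should give the Z-iodoalkene (hydroalumination–iodination).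

Step 2
Reactants: 3 (2Z)-3-iodobut-2-en-1-ol
Product: 4 {[(2Z)-3-iodobut-2-en-1-yl]oxy}trimethylsilane
Conditions: TMSCl, Et3N, CH2Cl2, 0 °C; filtered, concentrated and used directly
Reagents that add atoms: chlorotrimethylsilane, C[Si](C)(C)Cl
Why: Routine O-silylation of a primary alcohol (silyl ether formation) installs the silicon that step 3 transfers to carbon.

Step 3
Reactants: 4 {[(2Z)-3-iodobut-2-en-1-yl]oxy}trimethylsilane
Product: 7 (2Z)-3-(trimethylsilyl)but-2-en-1-ol, via (Z)-alkenyllithium 5 (not isolated), via lithium silylbutenolate 6 (not isolated)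
Conditions: t-BuLi (2.1 equiv), THF, −78 to 0 °C; then H2O
Reagents that add atoms: none
Why: Iodine–lithium exchange with retention gives the alkenyllithium, whose cis silyloxymethyl group passes its silicon to carbon through a five-membered silicate (1,4 O-to-C silyl migration, retro-Brook rearrangement), so the Z geometry should be kept.

Step 4
Reactants: 7 (2Z)-3-(trimethylsilyl)but-2-en-1-ol
Product: 8 [(2Z)-4-bromobut-2-en-2-yl]trimethylsilane
Conditions: CBr4, PPh3, CH2Cl2, 0 °C
Reagents that add atoms: tetrabromomethane, BrC(Br)(Br)Br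
Why: The Appel reaction converts the primary allylic alcohol to the bromide under neutral conditions that should neither protodesilylate nor isomerise the vinylsilane.

Step 5
Reactants: 9 phloroglucinol, 10 3-(3,4-dihydroxyphenyl)propanoic acid
Product: 11 3-(3,4-dihydroxyphenyl)-1-(2,4,6-trihydroxyphenyl)propan-1-one
Conditions: BF3·OEt2 (as solvent), 80 °C, Ar; then aq. NaOAc
Reagents that add atoms: none
Why: Friedel–Crafts acylation of the very electron-rich, threefold symmetric phloroglucinol by the free acid in boron trifluoride etherate should stop at the monoketone, because the acyl group deactivates the ring and only one regioisomer is possible.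

Step 6
Reactants: 11 3-(3,4-dihydroxyphenyl)-1-(2,4,6-trihydroxyphenyl)propan-1-one, 8 [(2Z)-4-bromobut-2-en-2-yl]trimethylsilane
Product: 12 3-(3,4-dihydroxyphenyl)-1-{2,4,6-trihydroxy-3-[(2Z)-3-(trimethylsilyl)but-2-en-1-yl]phenyl}propan-1-one
Conditions: DBU (1 equiv relative to 11), THF, 0 °C to rt, Ar; 8 as the limiting reagent; pH 5 buffer work-up
Reagents that add atoms: none
Why: C-Alkylation of the ambident acylphloroglucinol monoanion (SN2 at the primary allylic bromide) is the usual entry to nuclear prenyl-type chains; one equivalent of amidine base ionises only the acidic ketone-bearing ring, C3' and C5' are equivalent so a single C-monoalkyl isomer can form, and the alkene geometry is not touched.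

Step 7
Reactants: 12 3-(3,4-dihydroxyphenyl)-1-{2,4,6-trihydroxy-3-[(2Z)-3-(trimethylsilyl)but-2-en-1-yl]phenyl}propan-1-one
Product: 13 3-(3,4-dihydroxyphenyl)-1-{2,6-dihydroxy-4-[(methylsulfanyl)methoxy]-3-[(2Z)-3-(trimethylsilyl)but-2-en-1-yl]phenyl}propan-1-one
Conditions: MeSCH2Cl (1.1 equiv), KHCO3, NaI (cat.), DMF, rt, Ar
Reagents that add atoms: chloromethyl methyl sulfide, CSCCl
Why: Williamson-type O-alkylation under acidity control: bicarbonate ionises only the 4'-OH para to the ketone (a vinylogous acid), the 2'- and 6'-OH are chelated to the carbonyl and the catechol is less acidic, so the O,S-acetal should form on the oxygen that becomes O1.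

Step 8
Reactants: 13 3-(3,4-dihydroxyphenyl)-1-{2,6-dihydroxy-4-[(methylsulfanyl)methoxy]-3-[(2Z)-3-(trimethylsilyl)but-2-en-1-yl]phenyl}propan-1-one
Product: 14 2-[3-(3,4-diacetoxyphenyl)propanoyl]-5-[(methylsulfanyl)methoxy]-4-[(2Z)-3-(trimethylsilyl)but-2-en-1-yl]-1,3-phenylene diacetate
Conditions: Ac2O, pyridine, DMAP (cat.), CH2Cl2, 0 °C to rt
Reagents that add atoms: acetic anhydride, CC(=O)OC(C)=O
Why: DMAP-catalysed acetylation (nucleophilic acyl transfer) should esterify all four remaining phenols, the chelated ones included, without affecting the O,S-acetal or the vinylsilane.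

Step 9
Reactants: 14 2-[3-(3,4-diacetoxyphenyl)propanoyl]-5-[(methylsulfanyl)methoxy]-4-[(2Z)-3-(trimethylsilyl)but-2-en-1-yl]-1,3-phenylene diacetate
Product: 18 7-[3-(3,4-diacetoxyphenyl)propanoyl]-3-methyl-2,5-dihydro-1-benzoxepine-6,8-diyl diacetate, via dimethylsulfonium triflate 15 (not isolated), via aryloxymethyl cation 16 (not isolated), via β-silyl cation 17 (not isolated)
Conditions: MeOTf (1.5 equiv), 2,6-di-tert-butyl-4-methylpyridine, 4 Å MS, CH2Cl2 (0.01 M), −20 °C to rt; aq. NaHCO3
Reagents that add atoms: none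
Why: S-Methylation of the O,S-acetal gives sulfonium salt 15, which loses dimethyl sulfide to the aryloxymethyl cation 16 (O1=C2); the silicon-bearing alkene carbon C3 then bonds to C2 to give cation 17 at C4, β to silicon, and triflate removes the silyl group to leave C3=C4. The closest known reaction type is the vinylsilane-terminated cyclisation of oxocarbenium ions (a silicon-directed Prins ring closure), with the cation drawn from an O,S-acetal by a thiophile as in thioglycoside activation. The oxepine closes in the 7-endo-trig mode, both alkene carbons ending inside the ring. No stereocentre is formed; the ring needs a cis C3=C4 bond, and ipso substitution with retention carries the Z geometry of the vinylsilane (silicon cis to C5) into it. The step needs C2 to bond to C3 and not to C4 (6-exo closure to a chroman) or to an arene: hyperconjugation from the C–Si bond favours attack at C3 and desilylation makes it irreversible, whereas a C4 adduct is a less stabilised α-silyl cation that can revert by retro-Prins fragmentation. The acetates and the ketone deactivate both rings, high dilution disfavours intermolecular alkylation, and the hindered pyridine removes triflic acid that would protodesilylate the alkene.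

Step 10
Reactants: 18 7-[3-(3,4-diacetoxyphenyl)propanoyl]-3-methyl-2,5-dihydro-1-benzoxepine-6,8-diyl diacetate
Product: 19 3-(3,4-dihydroxyphenyl)-1-(6,8-dihydroxy-3-methyl-2,5-dihydro-1-benzoxepin-7-yl)propan-1-one
Conditions: K2CO3, degassed MeOH, 0 °C, Ar; then aq. citric acid to pH 5
Reagents that add atoms: none
Why: Base-catalysed transesterification (Zemplén-type methanolysis) cleaves the four aryl acetates far faster than it affects the allyl aryl ether, the ketone or the ring alkene, and exclusion of air protects the catechol.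

Compound list
1 | but-2-yn-1-ol | CC#CCO | starting material
2 | cyclic sodium alkenylalanate: five-membered O–Al–C3 chelate of the (Z)-but-2-en-1-olate with two 2-methoxyethoxy groups on aluminium (formed in the flask) | CC1=CCO[Al-]1(OCCOC)OCCOC.[Na+] | intermediate
3 | (2Z)-3-iodobut-2-en-1-ol | C/C(I)=C/CO | intermediate
4 | {[(2Z)-3-iodobut-2-en-1-yl]oxy}trimethylsilane | C/C(I)=C/CO[Si](C)(C)C | intermediate
5 | {(2E)-4-[(trimethylsilyl)oxy]but-2-en-2-yl}lithium (formed in the flask) | C/C([Li])=C/CO[Si](C)(C)C | intermediate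
6 | lithium (2Z)-3-(trimethylsilyl)but-2-en-1-olate (formed in the flask) | C/C(=C/C[O-])[Si](C)(C)C.[Li+] | intermediate
7 | (2Z)-3-(trimethylsilyl)but-2-en-1-ol | C/C(=C/CO)[Si](C)(C)C | intermediate
8 | [(2Z)-4-bromobut-2-en-2-yl]trimethylsilane | C/C(=C/CBr)[Si](C)(C)C | intermediate
9 | phloroglucinol (benzene-1,3,5-triol) | Oc1cc(O)cc(O)c1 | starting material
10 | 3-(3,4-dihydroxyphenyl)propanoic acid | O=C(O)CCc1ccc(O)c(O)c1 | starting material
11 | 3-(3,4-dihydroxyphenyl)-1-(2,4,6-trihydroxyphenyl)propan-1-one | O=C(CCc1ccc(O)c(O)c1)c1c(O)cc(O)cc1O | intermediate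
12 | 3-(3,4-dihydroxyphenyl)-1-{2,4,6-trihydroxy-3-[(2Z)-3-(trimethylsilyl)but-2-en-1-yl]phenyl}propan-1-one | Oc1cc(O)c(C(=O)CCc2ccc(O)c(O)c2)c(O)c1C/C=C(C)\[Si](C)(C)C | intermediate
13 | 3-(3,4-dihydroxyphenyl)-1-{2,6-dihydroxy-4-[(methylsulfanyl)methoxy]-3-[(2Z)-3-(trimethylsilyl)but-2-en-1-yl]phenyl}propan-1-one | CSCOc1cc(O)c(C(=O)CCc2ccc(O)c(O)c2)c(O)c1C/C=C(C)\[Si](C)(C)C | intermediate
14 | 2-[3-(3,4-diacetoxyphenyl)propanoyl]-5-[(methylsulfanyl)methoxy]-4-[(2Z)-3-(trimethylsilyl)but-2-en-1-yl]-1,3-phenylene diacetate (precursor of the key step) | CSCOc1cc(OC(C)=O)c(C(=O)CCc2ccc(OC(C)=O)c(OC(C)=O)c2)c(OC(C)=O)c1C/C=C(C)\[Si](C)(C)C | intermediate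
15 | dimethylsulfonium triflate of 14, S-methylated at the O,S-acetal sulfur (formed in the flask) | C[S+](C)COc1cc(OC(C)=O)c(C(=O)CCc2ccc(OC(C)=O)c(OC(C)=O)c2)c(OC(C)=O)c1C/C=C(C)\[Si](C)(C)C.[O-]S(=O)(=O)C(F)(F)F | intermediate
16 | aryloxymethyl cation (O1=C2 oxocarbenium) triflate (formed in the flask) | C=[O+]c1cc(OC(C)=O)c(C(=O)CCc2ccc(OC(C)=O)c(OC(C)=O)c2)c(OC(C)=O)c1C/C=C(C)\[Si](C)(C)C.[O-]S(=O)(=O)C(F)(F)F | intermediate
17 | ring-closed β-silyl cation: C4 cation of the 3-methyl-3-(trimethylsilyl)-2,3,4,5-tetrahydro-1-benzoxepine, triflate, transient and racemic at C3 (formed in the flask) | CC1([Si](C)(C)C)[CH+]Cc2c(cc(OC(C)=O)c(C(=O)CCc3ccc(OC(C)=O)c(OC(C)=O)c3)c2OC(C)=O)OC1.[O-]S(=O)(=O)C(F)(F)F | intermediate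
18 | 7-[3-(3,4-diacetoxyphenyl)propanoyl]-3-methyl-2,5-dihydro-1-benzoxepine-6,8-diyl diacetate (product of the key step) | CC1=CCc2c(cc(OC(C)=O)c(C(=O)CCc3ccc(OC(C)=O)c(OC(C)=O)c3)c2OC(C)=O)OC1 | intermediate
19 | 3-(3,4-dihydroxyphenyl)-1-(6,8-dihydroxy-3-methyl-2,5-dihydro-1-benzoxepin-7-yl)propan-1-one | CC1=CCc2c(cc(O)c(C(=O)CCc3ccc(O)c(O)c3)c2O)OC1 | target

Total step count: 10
Longest linear sequence: 9 steps (1 → 3 → 4 → 7 → 8 → 12 → 13 → 14 → 18 → 19); step 5 supplies 11 in one step from 9 and 10.

Steps most likely to fail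

Step 9. The cation may bond to C4 instead of C3, closing a six-membered ring and leaving an α-silyl cation that escapes by hydride shift or proton loss. Silicon may also be lost to adventitious acid before ring closure, or the cation may alkylate an arene of a second molecule. The fallback forms C3=C4 last by ring-closing metathesis; it sets out from 11 and comes back to the route at 18. Dihydrochalcone 11 would be C-alkylated with allyl bromide (DBU, THF) to 1-(3-allyl-2,4,6-trihydroxyphenyl)-3-(3,4-dihydroxyphenyl)propan-1-one F1. This would be alkylated on the 4'-oxygen with 3-chloro-2-methylpropene (KHCO3, NaI, DMF) to 1-{3-allyl-2,6-dihydroxy-4-[(2-methylprop-2-en-1-yl)oxy]phenyl}-3-(3,4-dihydroxyphenyl)propan-1-one F2, then peracetylated (Ac2O, pyridine, DMAP) to 4-allyl-2-[3-(3,4-diacetoxyphenyl)propanoyl]-5-[(2-methylprop-2-en-1-yl)oxy]-1,3-phenylene diacetate F3. Grubbs second-generation catalyst (CH2Cl2, 40 °C) should then join the allyl and methallyl groups with loss of ethene, an established route to 3-methyl-2,5-dihydro-1-benzoxepines, and give 18.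

Step 6. The ambident anion may alkylate on oxygen or twice on carbon, and a catechol oxygen may compete. The fallback makes both aryl–carbon bonds by directed ortho-metalation, so no ambident anion is involved; it sets out from 9, 8 and 10 and comes back at 12. Phloroglucinol 9 would be converted (NaH, MOMCl, DMF) to 1,3,5-tris(methoxymethoxy)benzene F4. Lithiation between two acetal oxygens (n-BuLi, THF, 0 °C), copper catalysis (CuI) and alkylation with 8 should give trimethyl{(2Z)-4-[2,4,6-tris(methoxymethoxy)phenyl]but-2-en-2-yl}silane F5. Acid 10 would be coupled (MeNHOMe·HCl, EDC·HCl, N-methylmorpholine) to 3-(3,4-dihydroxyphenyl)-N-methoxy-N-methylpropanamide F6 and protected (MOMCl, i-Pr2NEt) as 3-[3,4-bis(methoxymethoxy)phenyl]-N-methoxy-N-methylpropanamide F7. A second lithiation of F5 (n-BuLi, TMEDA, THF, 0 °C) and addition to F7 should give 3-[3,4-bis(methoxymethoxy)phenyl]-1-{2,4,6-tris(methoxymethoxy)-3-[(2Z)-3-(trimethylsilyl)but-2-en-1-yl]phenyl}propan-1-one F8. Brief treatment with methanolic HCl at room temperature would remove the five acetals and give 12.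

Step 7. Site selectivity may be lost through alkylation at the 6'-oxygen, at a catechol oxygen or at a second hydroxyl. The fallback distinguishes O4' by selective deacylation instead of selective alkylation; it sets out from 12 and comes back at 14. Exhaustive acetylation of 12 (Ac2O, pyridine, DMAP) would give 2-[3-(3,4-diacetoxyphenyl)propanoyl]-4-[(2Z)-3-(trimethylsilyl)but-2-en-1-yl]benzene-1,3,5-triyl triacetate F9. Thiophenol and imidazole (NMP, 0 °C) should cleave only the acetate para to the ketone, whose phenoxide is the best leaving group, to give 2-[3-(3,4-diacetoxyphenyl)propanoyl]-5-hydroxy-4-[(2Z)-3-(trimethylsilyl)but-2-en-1-yl]-1,3-phenylene diacetate F10. Alkylation of this single free phenol (MeSCH2Cl, NaI, i-Pr2NEt, MeCN, rt) would give 14.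

Further compounds
F1 | step 9 | 1-(3-allyl-2,4,6-trihydroxyphenyl)-3-(3,4-dihydroxyphenyl)propan-1-one | C=CCc1c(O)cc(O)c(C(=O)CCc2ccc(O)c(O)c2)c1O
F2 | step 9 | 1-{3-allyl-2,6-dihydroxy-4-[(2-methylprop-2-en-1-yl)oxy]phenyl}-3-(3,4-dihydroxyphenyl)propan-1-one | C=CCc1c(OCC(C)=C)cc(O)c(C(=O)CCc2ccc(O)c(O)c2)c1O
F3 | step 9 | 4-allyl-2-[3-(3,4-diacetoxyphenyl)propanoyl]-5-[(2-methylprop-2-en-1-yl)oxy]-1,3-phenylene diacetate | C=CCc1c(OCC(C)=C)cc(OC(C)=O)c(C(=O)CCc2ccc(OC(C)=O)c(OC(C)=O)c2)c1OC(C)=O
F4 | step 6 | 1,3,5-tris(methoxymethoxy)benzene | COCOc1cc(OCOC)cc(OCOC)c1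
F5 | step 6 | trimethyl{(2Z)-4-[2,4,6-tris(methoxymethoxy)phenyl]but-2-en-2-yl}silane | COCOc1cc(OCOC)c(C/C=C(C)\[Si](C)(C)C)c(OCOC)c1
F6 | step 6 | 3-(3,4-dihydroxyphenyl)-N-methoxy-N-methylpropanamide | CON(C)C(=O)CCc1ccc(O)c(O)c1
F7 | step 6 | 3-[3,4-bis(methoxymethoxy)phenyl]-N-methoxy-N-methylpropanamide | CON(C)C(=O)CCc1ccc(OCOC)c(OCOC)c1
F8 | step 6 | 3-[3,4-bis(methoxymethoxy)phenyl]-1-{2,4,6-tris(methoxymethoxy)-3-[(2Z)-3-(trimethylsilyl)but-2-en-1-yl]phenyl}propan-1-one | COCOc1cc(OCOC)c(C(=O)CCc2ccc(OCOC)c(OCOC)c2)c(OCOC)c1C/C=C(C)\[Si](C)(C)C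
F9 | step 7 | 2-[3-(3,4-diacetoxyphenyl)propanoyl]-4-[(2Z)-3-(trimethylsilyl)but-2-en-1-yl]benzene-1,3,5-triyl triacetate | CC(=O)Oc1cc(OC(C)=O)c(C(=O)CCc2ccc(OC(C)=O)c(OC(C)=O)c2)c(OC(C)=O)c1C/C=C(C)\[Si](C)(C)C
F10 | step 7 | 2-[3-(3,4-diacetoxyphenyl)propanoyl]-5-hydroxy-4-[(2Z)-3-(trimethylsilyl)but-2-en-1-yl]-1,3-phenylene diacetate | Oc1cc(OC(C)=O)c(C(=O)CCc2ccc(OC(C)=O)c(OC(C)=O)c2)c(OC(C)=O)c1C/C=C(C)\[Si](C)(C)C
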